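## Structural features

Compound 13 is a chalcone. A 4-hydroxyphenyl ring (ring C) is joined through an (E)-propenone chain to C6 of a 2,2-dimethylchroman, whose arene (ring A) is a phloroglucinol unit and whose dihydropyran (ring B) is fused to it at C4a–C8a. In chroman numbering, O1 is followed by the gem-dimethyl carbon C2, the secondary carbinol C3, the methylene C4 and the ring carbon C4a. The acyl carbon sits on C6, between the hydroxyls on C5 and C7 and para to C8a–O1, and C8 carries the only hydrogen of ring A. C3 is the sole stereocentre, (R), and has no stereogenic neighbour, because it lies between the quaternary C2 and the methylene C4; its configuration must therefore come from a reagent. The fragile parts are the 2',6'-dihydroxychalcone (closure to flavanones under acid or base, an enone that does not survive hydrogenation), the tertiary alkyl aryl ether O1–C2 with the adjacent C3 carbinol (ionization or dehydration under strong acid), and the very electron-rich ring A. The real difficulty is threefold: ring B must be annulated onto a pentasubstituted arene in the one orientation that places O1 para to the acyl carbon, an isolated carbinol flanked by two sp3 carbons must be made as one enantiomer, and the enone must arrive late under mild conditions. The key step uses the fact that C4 is a plain methylene bonded to C4a, a ring carbon ortho to O1 and activated by the oxygens on C5 (ortho) and C7 (para). A carbenoid generated at C4 on a chain hanging from O1 can substitute that carbon, and since a 4-O-alkylated 2,4,6-trioxygenated benzoate has two equivalent ortho carbons, only one constitution can result; C3 emerges as a ketone between two sterically very different carbons.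

## Logic of the disconnections

**13 to 11 and 12.** The bond between the ketone carbon and the α-carbon of the enone is cut, and the ketone carbon is returned to the formyl level. The cut is made here because either hydroxyl ortho to the acyl group can hold a metal next to the formyl C–H bond, so the enone can be assembled by addition of that bond across a terminal alkyne. This removes ring C and the enone in one convergent, redox-neutral step that needs no protecting group and leaves no deprotection after the sensitive chalcone exists. The forward step must deliver the linear (E)-enone, tolerate four free hydroxyls, and stop before the product closes to a flavanone.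

**11 to 8 by way of 10 and 9.** The two O–benzyl bonds are cut and the C6 carbon is moved from formyl back to ester. Benzyl ethers are chosen over methyl ethers because they fall to neutral hydrogenolysis; Lewis-acid demethylation would have to remove two ethers flanking one carbonyl and would endanger the tertiary ether O1–C2 and the C3 carbinol. The ester is the form of the C6 carbon that survives enolate, carbenoid and borane chemistry. The demands are that the oxidation touches only the benzylic alcohol and that hydrogenolysis stops short of the formyl group.

**8 to 7.** The C3–H bond is cut, which removes the only stereocentre and returns a ketone. This works because the carbonyl lies between a quaternary carbon and a methylene, a large steric difference that a chiral reducing system can read. The forward step must give high facial selectivity and leave the ester alone.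

**7 to 6.** The C4–C4a bond is cut and ring B is opened, giving an acyclic aryl ether with a diazoketone terminus. The bond is chosen because C4a is the most nucleophilic carbon of the arene and the symmetry of 6 removes any regiochemical question. The forward step must favour aromatic substitution over ring expansion, C–H insertion and carbene dimerization.

**6 to 4 by way of 5.** The carbon–nitrogen bond of the diazo group is cut, leaving a methyl ketone. Diazo transfer onto an activated methyl ketone avoids any diazoalkane reagent and any acid chloride, and saves steps compared with building the diazoketone from a carboxylic acid. The forward step needs enolization on one side only, which the quaternary α'-carbon guarantees.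

**4 to 1 and 2 by way of 3.** The two benzyl ether bonds and the O–C bond to the tertiary carbon are cut. Of the three hydroxyls of 1, only the one para to the ester is free of hydrogen bonding and it is the most acidic, so it can be alkylated first and the chelated pair protected afterwards. The forward step must achieve mono-O-alkylation at a tertiary α-keto carbon without elimination.

## Other disconnections considered

Alternative 1: The cut is the O1–C2 ether bond of ring B, made on a flavanone that hides one of the two phenols next to the side chain. In the forward sense 8-prenylnaringenin A1 would be epoxidized enantioselectively (Shi epoxidation of the trisubstituted alkene, phenols masked as esters) to the (R)-epoxide A2. Brønsted acid would then let the neighbouring phenol attack the tertiary epoxide carbon in a 6-endo opening to give the pyranoflavanone A3, and base would open the flavanone ring to 13.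
- In its favour: the whole C20 skeleton is present from the start, no carbon–carbon bond and no redox adjustment at the acyl carbon is needed, and attack at the tertiary carbon leaves the carbinol carbon untouched, so (R)-epoxide maps directly onto (R)-C3.
- Against it here: 6-endo closure competes with 5-exo attack at the secondary carbon, which would give a hydroxyisopropyl-dihydrofuran. The asymmetric epoxidation must be run on a polyphenol. The last step is an equilibrium between a 2',6'-dihydroxychalcone and two possible flavanones that must be driven and quenched carefully. A1 is costly, or must be made by a prenylation with its own regiochemical problem.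
- Comparison: on step economy this alternative is better than the chosen plan. On stereocontrol the two are equal in kind (reagent-controlled oxidation against reagent-controlled reduction). On constitution the chosen plan is more secure, because symmetry removes the regiochemical question that A2 poses. Both end at the same delicate chalcone, so neither gains there.

Alternative 2: The cut is the C3–O bond, introduced on a preformed ring B. The chromene A4 would be epoxidized with the (R,R)-(salen)MnCl catalyst (a complex of trivalent manganese) and NaOCl to the cis-epoxide A5 (Jacobsen epoxidation). The benzylic C4–O bond would then be cleaved reductively to reach the C3-carbinol stage of the chosen route.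
- In its favour: 2,2-dimethylchromenes are the privileged substrate class of this epoxidation, so the precedent for high enantioselectivity is better than for reduction of a dialkyl ketone. No diazo compound is handled, which is also better. The benzylic position is so electron-rich that reductive opening should go at C4 only.
- Against it here: the same electron richness makes A5 prone to ionization at C4 and rearrangement to chromanones. The C5 ether sits peri to the alkene and may disturb the approach to the catalyst. Hypochlorite can chlorinate the arene at C8. A second stereocentre is made only to be erased. The methyl ethers of A4 would have to be exchanged for removable groups for the reasons given above.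
- Comparison: step count to the carbinol is equal (alkylation, protection, cyclization, epoxidation, reduction against alkylation, protection, diazo transfer, cyclization, reduction). Stereochemical precedent favours the alternative; intermediate stability and functional-group economy favour the chosen plan.

Alternative 3: The cut is the C3–C4 bond with C4 at the ketone level. A chiral triazolium-derived carbene would convert the aryl aldehyde of the dialdehyde A6 into its Breslow intermediate, which would add to the tethered α-aryloxy aldehyde in an intramolecular crossed benzoin reaction to give the 3-hydroxychroman-4-one A7.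
- In its favour: ring closure and stereocentre are created in one organocatalytic step, without metal or diazo compound; on that count it is better than the chosen plan.
- Against it here: the formyl group must first be placed on one of the two equivalent ortho carbons, which costs steps. The aryl aldehyde is flanked by two ortho oxygens and is a poor acyl-anion precursor, while the aliphatic aldehyde competes for the carbene. Precedent is strong for aldehyde–ketone closures and thin for aldehyde–aldehyde ones. The C3–H of A7 is α to a ketone and can epimerize through the enediol. The C4 carbonyl, a vinylogous carbonate, must then be removed without touching C3.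
- Comparison: the alternative is more convergent in bond-forming events, but needs roughly three more steps, and its stereocentre is less secure once formed. The chosen plan sets C3 after all enolizable stages are past.

Key step: step 4

Remark on the chemistry: chroman numbering is used throughout; the skeletons of 6 and 7 map onto ring A and ring B of 13 without correction (ester carbon on C6, para to O1), the oxygens on C5 and C7 are carried as benzyl ethers, and C3 is (R) as the SMILES of 13 specifies.

## Route

Step 1
Reactants: 1 methyl 2,4,6-trihydroxybenzoate; 2 3-bromo-3-methylbutan-2-one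
Product: 3 methyl 2,6-dihydroxy-4-[(2-methyl-3-oxobutan-2-yl)oxy]benzoate
Conditions: K2CO3 (1.1 equiv), 2 (1.5 equiv), DMF, 50 °C
Reagents that add atoms: none
Why: Williamson-type O-alkylation of a phenoxide by an α-bromo ketone, which is activated for substitution even at a tertiary carbon; the 4-hydroxyl is the most acidic and the only one not held in a hydrogen bond to the ester, so one equivalent of weak base should alkylate it selectively.

Step 2
Reactants: 3 methyl 2,6-dihydroxy-4-[(2-methyl-3-oxobutan-2-yl)oxy]benzoate
Product: 4 methyl 2,6-bis(benzyloxy)-4-[(2-methyl-3-oxobutan-2-yl)oxy]benzoate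
Conditions: BnBr, K2CO3, Bu4NI (cat.), DMF, 60 °C
Reagents that add atoms: benzyl bromide, BrCc1ccccc1
Why: Williamson benzylation of the two chelated hydroxyls under more forcing conditions; K2CO3 is too weak to enolize the methyl ketone to a useful extent, so C-benzylation should not compete.

Step 3
Reactants: 4 methyl 2,6-bis(benzyloxy)-4-[(2-methyl-3-oxobutan-2-yl)oxy]benzoate
Product: 6 methyl 2,6-bis(benzyloxy)-4-[(4-diazo-2-methyl-3-oxobutan-2-yl)oxy]benzoate, via trifluoroacetyl diketone 5 (not isolated)
Conditions: LiN(SiMe3)2, THF, −78 °C; CF3CO2CH2CF3; aq. HCl work-up; then p-ABSA, Et3N, H2O, MeCN, rt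
Reagents that add atoms: 2,2,2-trifluoroethyl trifluoroacetate, O=C(OCC(F)(F)F)C(F)(F)F (trifluoroacetyl group, present only in 5); 4-acetamidobenzenesulfonyl azide, CC(=O)Nc1ccc(cc1)S(=O)(=O)N=[N+]=[N-] (the two nitrogen atoms of 6)
Why: Regitz-type detrifluoroacetylative diazo transfer: the lithium enolate can form only on the methyl side because the other α-carbon is quaternary, Claisen-type trifluoroacetylation gives the activated 1,3-diketone 5, and the sulfonyl azide transfers N2 to its central carbon with loss of the trifluoroacetyl group; the doubly ortho-substituted benzoate and the benzyl ethers are inert to the amide base at −78 °C.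

Step 4
Reactants: 6 methyl 2,6-bis(benzyloxy)-4-[(4-diazo-2-methyl-3-oxobutan-2-yl)oxy]benzoate
Product: 7 methyl 5,7-bis(benzyloxy)-2,2-dimethyl-3-oxochroman-6-carboxylate
Conditions: Rh2(OAc)4 (1 mol %), CH2Cl2, reflux, slow addition of 6, N2
Reagents that add atoms: none
Why: Rh2(OAc)4 takes up the diazo carbon of 6, nitrogen is lost and an electrophilic carbenoid forms on the divalent rhodium core. The carbenoid carbon is attacked by the ring carbon ortho to the tethering oxygen, which is also ortho to one benzyloxy group and para to the other; the resulting arenium (or ring-opened norcaradiene) intermediate rearomatizes by hydrogen shift, so the aromatic C–H is substituted and the C4–C4a bond is formed. The closest known reaction type is the dirhodium tetracarboxylate-catalysed intramolecular aromatic substitution of aryloxy α-diazoketones to chroman-3-ones. Ring B closes as a six-membered ring in which the new bond joins the carbenoid carbon to the arene carbon and the Rh=C bond lies outside the ring (6-exo with respect to the electrophile). No stereocentre is created, because C3 appears as a ketone. Regioselectivity needs no control, since the two ortho carbons of the 4-O-alkylated benzoate are equivalent and either gives O1 para to the C6 ester. Chemoselectivity over cycloheptatriene formation rests on the three donor oxygens, which favour heterolytic opening to the arenium ion; C–H insertion is disfavoured because the only aliphatic C–H bonds within reach (the gem-dimethyl groups) would give a cyclobutanone. The gem-dimethyl group also biases the tether towards the folded conformer, and slow addition under dry conditions should suppress carbene dimerization and O–H insertion.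

Step 5
Reactants: 7 methyl 5,7-bis(benzyloxy)-2,2-dimethyl-3-oxochroman-6-carboxylate
Product: 8 methyl (3R)-5,7-bis(benzyloxy)-3-hydroxy-2,2-dimethylchroman-6-carboxylate
Conditions: (S)-2-methyl-CBS-oxazaborolidine (15 mol %), BH3·SMe2, THF, −20 °C, slow addition of 7; MeOH quench
Reagents that add atoms: none
Why: Corey–Bakshi–Shibata reduction: the ketone binds the ring boron through the lone pair on the side of the smaller C4 methylene, the quaternary C2 points away from the catalyst, and hydride is delivered from the nitrogen-bound borane through a six-membered transition state; with the (S)-catalyst and C2 as the large group this face gives (3R), the same sense as acetophenone to (R)-1-phenylethanol. A reduction governed by steric difference is preferred over arene-directed transfer hydrogenation because neither flank of this ketone is an aryl group; the ester is not reduced by borane at this temperature.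

Step 6
Reactants: 8 methyl (3R)-5,7-bis(benzyloxy)-3-hydroxy-2,2-dimethylchroman-6-carboxylate
Product: 9 (3R)-5,7-bis(benzyloxy)-6-(hydroxymethyl)-2,2-dimethylchroman-3-ol
Conditions: LiAlH4, THF, 0 °C to rt; H2O, aq. NaOH work-up
Reagents that add atoms: none
Why: Hydride reduction of the ester to the primary benzylic alcohol; the C3 carbinol is carried as its alkoxide, benzyl ethers are inert, and the basic work-up avoids ionization of the electron-rich benzylic alcohol.

Step 7
Reactants: 9 (3R)-5,7-bis(benzyloxy)-6-(hydroxymethyl)-2,2-dimethylchroman-3-ol
Product: 10 (3R)-5,7-bis(benzyloxy)-3-hydroxy-2,2-dimethylchroman-6-carbaldehyde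
Conditions: activated MnO2 (excess), CH2Cl2, rt
Reagents that add atoms: none
Why: Chemoselective oxidation of a benzylic alcohol by MnO2; the aliphatic secondary alcohol at C3 is not oxidized under these conditions and the aldehyde is not taken further in the absence of water.

Step 8
Reactants: 10 (3R)-5,7-bis(benzyloxy)-3-hydroxy-2,2-dimethylchroman-6-carbaldehyde
Product: 11 (3R)-3,5,7-trihydroxy-2,2-dimethylchroman-6-carbaldehyde
Conditions: H2 (1 atm), Pd/C (10 %), EtOAc, rt, stopped after two equivalents of H2
Reagents that add atoms: none
Why: Catalytic hydrogenolysis of aryl benzyl ethers under neutral conditions, which spares the tertiary ether O1–C2 and the C3 carbinol; the formyl group is a vinylogous ester deactivated by three donor oxygens and by hydrogen bonding, so it should survive if the uptake is monitored.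

Step 9
Reactants: 11 (3R)-3,5,7-trihydroxy-2,2-dimethylchroman-6-carbaldehyde; 12 4-ethynylphenol
Product: 13 (2E)-3-(4-hydroxyphenyl)-1-[(3R)-3,5,7-trihydroxy-2,2-dimethylchroman-6-yl]prop-2-en-1-one
Conditions: [Rh(cod)Cl]2 (2.5 mol %), dppf (5 mol %), Na2CO3 (10 mol %), 1,4-dioxane, 80 °C, argon, slow addition of 12
Reagents that add atoms: none
Why: Chelation-assisted rhodium-catalysed hydroacylation of an alkyne by a salicylaldehyde: a hydroxyl ortho to the formyl group binds monovalent rhodium as the phenoxide, oxidative addition of the formyl C–H gives a five-membered acyl hydride chelate of trivalent rhodium that resists decarbonylation, syn hydrometalation of 12 places rhodium on the terminal carbon, and reductive elimination forms the acyl–vinyl bond, so the enone should be linear and (E). No stereocentre is touched and no protecting group has to be removed afterwards.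

## Compound list

1 | methyl 2,4,6-trihydroxybenzoate | COC(=O)c1c(O)cc(O)cc1O | starting material
2 | 3-bromo-3-methylbutan-2-one | CC(=O)C(C)(C)Br | starting material
3 | methyl 2,6-dihydroxy-4-[(2-methyl-3-oxobutan-2-yl)oxy]benzoate | COC(=O)c1c(O)cc(OC(C)(C)C(C)=O)cc1O | intermediate
4 | methyl 2,6-bis(benzyloxy)-4-[(2-methyl-3-oxobutan-2-yl)oxy]benzoate | COC(=O)c1c(OCc2ccccc2)cc(OC(C)(C)C(C)=O)cc1OCc1ccccc1 | intermediate
5 | methyl 2,6-bis(benzyloxy)-4-[(6,6,6-trifluoro-2-methyl-3,5-dioxohexan-2-yl)oxy]benzoate | COC(=O)c1c(OCc2ccccc2)cc(OC(C)(C)C(=O)CC(=O)C(F)(F)F)cc1OCc1ccccc1 | intermediate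
6 | methyl 2,6-bis(benzyloxy)-4-[(4-diazo-2-methyl-3-oxobutan-2-yl)oxy]benzoate | COC(=O)c1c(OCc2ccccc2)cc(OC(C)(C)C(=O)C=[N+]=[N-])cc1OCc1ccccc1 | intermediate
7 | methyl 5,7-bis(benzyloxy)-2,2-dimethyl-3-oxochroman-6-carboxylate | COC(=O)c1c(OCc2ccccc2)cc2OC(C)(C)C(=O)Cc2c1OCc1ccccc1 | intermediate
8 | methyl (3R)-5,7-bis(benzyloxy)-3-hydroxy-2,2-dimethylchroman-6-carboxylate | COC(=O)c1c(OCc2ccccc2)cc2OC(C)(C)[C@H](O)Cc2c1OCc1ccccc1 | intermediate
9 | (3R)-5,7-bis(benzyloxy)-6-(hydroxymethyl)-2,2-dimethylchroman-3-ol | OCc1c(OCc2ccccc2)cc2OC(C)(C)[C@H](O)Cc2c1OCc1ccccc1 | intermediate
10 | (3R)-5,7-bis(benzyloxy)-3-hydroxy-2,2-dimethylchroman-6-carbaldehyde | O=Cc1c(OCc2ccccc2)cc2OC(C)(C)[C@H](O)Cc2c1OCc1ccccc1 | intermediate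
11 | (3R)-3,5,7-trihydroxy-2,2-dimethylchroman-6-carbaldehyde | O=Cc1c(O)cc2OC(C)(C)[C@H](O)Cc2c1O | intermediate
12 | 4-ethynylphenol | C#Cc1ccc(O)cc1 | starting material
13 | (2E)-3-(4-hydroxyphenyl)-1-[(3R)-3,5,7-trihydroxy-2,2-dimethylchroman-6-yl]prop-2-en-1-one | CC1(C)Oc2cc(O)c(C(=O)/C=C/c3ccc(O)cc3)c(O)c2C[C@H]1O | target

## Step count and least certain steps

Total step count: 9 steps. Longest linear sequence: 9 steps (1 to 13); 2 and 12 enter as purchased reagents.

**Step 4 (key step).** The most likely failure is diversion of the carbenoid into the cycloheptatriene (Buchner) manifold or into carbene dimerization, followed by enolization and air oxidation of the chroman-3-one during isolation. The fallback drops the metal carbenoid. It sets out from 6 and treats it with CF3CO2H in CH2Cl2 at low temperature, so that the protonated diazoketone (an α-keto diazonium ion) alkylates the activated ortho carbon in an intramolecular Friedel–Crafts reaction. It returns to the route at 7 and makes no new compound.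

**Step 9.** Three processes threaten it: hydrometalation with rhodium on the internal alkyne carbon (leading to the branched enone), oligomerization of the terminal alkyne on rhodium, and base-promoted oxa-Michael closure of the 2',6'-dihydroxychalcone to a flavanone at 80 °C. The fallback builds the enone by aldol condensation and sets out from 10.
- Excess MeMgBr in THF adds to the formyl group to give (3R)-5,7-bis(benzyloxy)-6-(1-hydroxyethyl)-2,2-dimethylchroman-3-ol F1, as a mixture at the new carbinol.
- MnO2 oxidizes only the benzylic carbinol to 1-[(3R)-5,7-bis(benzyloxy)-3-hydroxy-2,2-dimethylchroman-6-yl]ethan-1-one F2.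
- Claisen–Schmidt condensation with 4-(benzyloxy)benzaldehyde (O=Cc1ccc(OCc2ccccc2)cc1; KOH, EtOH) gives (2E)-1-[(3R)-5,7-bis(benzyloxy)-3-hydroxy-2,2-dimethylchroman-6-yl]-3-[4-(benzyloxy)phenyl]prop-2-en-1-one F3.
- BCl3 with pentamethylbenzene as cation scavenger in CH2Cl2 at −78 °C removes the three benzyl groups without reducing the enone, and the route is rejoined at 13.

**Step 1.** The tertiary bromide may lose HBr by elimination, may substitute at the methyl carbon through an oxyallyl or cyclopropanone pathway, or may alkylate more than one hydroxyl. The fallback uses an α-bromo ester that has no second enolizable position and sets out from 1.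
- Alkylation with ethyl 2-bromo-2-methylpropanoate (CCOC(=O)C(C)(C)Br; K2CO3, DMF) gives methyl 4-[(1-ethoxy-2-methyl-1-oxopropan-2-yl)oxy]-2,6-dihydroxybenzoate F4.
- Benzylation as in step 2 gives methyl 2,6-bis(benzyloxy)-4-[(1-ethoxy-2-methyl-1-oxopropan-2-yl)oxy]benzoate F5.
- LiOH in aqueous THF hydrolyses only the aliphatic ethyl ester, the benzoate being shielded by two ortho substituents, to give 2-[3,5-bis(benzyloxy)-4-(methoxycarbonyl)phenoxy]-2-methylpropanoic acid F6.
- (COCl)2 with catalytic DMF gives methyl 2,6-bis(benzyloxy)-4-[(1-chloro-2-methyl-1-oxopropan-2-yl)oxy]benzoate F7.
- F7 acylates (trimethylsilyl)diazomethane (C[Si](C)(C)C=[N+]=[N-]; Et3N, MeCN/THF, 0 °C), and the route is rejoined at 6.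

**Step 5.** Facial selectivity may erode through uncatalysed borane reduction or through coordination of the aryloxy oxygen to boron, which would blur the large/small distinction; the configuration of 8 should in any case be confirmed before going on. The fallback replaces asymmetric induction by resolution and sets out from 7.
- NaBH4 in MeOH gives racemic methyl 5,7-bis(benzyloxy)-3-hydroxy-2,2-dimethylchroman-6-carboxylate F8.
- Esterification with (S)-2-methoxy-2-phenylacetic acid (CO[C@H](C(=O)O)c1ccccc1; DCC, DMAP) gives two diastereomers separable by chromatography or crystallization: methyl (3R)-5,7-bis(benzyloxy)-3-{[(2S)-2-methoxy-2-phenylacetyl]oxy}-2,2-dimethylchroman-6-carboxylate F9 and methyl (3S)-5,7-bis(benzyloxy)-3-{[(2S)-2-methoxy-2-phenylacetyl]oxy}-2,2-dimethylchroman-6-carboxylate F10.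
- LiAlH4 on F9 cleaves the auxiliary ester and reduces the benzoate in the same operation, so the route is rejoined at 9.

**Step 8.** Hydrogenation may run on from the benzyl ethers to the formyl group (reduction to the alcohol and hydrogenolysis to a methyl group). The fallback replaces hydrogenolysis by Lewis-acid cleavage: it sets out from 10, uses BCl3 with pentamethylbenzene in CH2Cl2 at −78 °C, where chelation to the formyl oxygen speeds loss of both ortho benzyl groups, and returns at 11 without any new compound.

## Further compounds

F0 | step 4 | none | none
F1 | step 9 | (3R)-5,7-bis(benzyloxy)-6-(1-hydroxyethyl)-2,2-dimethylchroman-3-ol | CC(O)c1c(OCc2ccccc2)cc2OC(C)(C)[C@H](O)Cc2c1OCc1ccccc1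
F2 | step 9 | 1-[(3R)-5,7-bis(benzyloxy)-3-hydroxy-2,2-dimethylchroman-6-yl]ethan-1-one | CC(=O)c1c(OCc2ccccc2)cc2OC(C)(C)[C@H](O)Cc2c1OCc1ccccc1
F3 | step 9 | (2E)-1-[(3R)-5,7-bis(benzyloxy)-3-hydroxy-2,2-dimethylchroman-6-yl]-3-[4-(benzyloxy)phenyl]prop-2-en-1-one | O=C(/C=C/c1ccc(OCc2ccccc2)cc1)c1c(OCc2ccccc2)cc2OC(C)(C)[C@H](O)Cc2c1OCc1ccccc1
F4 | step 1 | methyl 4-[(1-ethoxy-2-methyl-1-oxopropan-2-yl)oxy]-2,6-dihydroxybenzoate | CCOC(=O)C(C)(C)Oc1cc(O)c(C(=O)OC)c(O)c1
F5 | step 1 | methyl 2,6-bis(benzyloxy)-4-[(1-ethoxy-2-methyl-1-oxopropan-2-yl)oxy]benzoate | CCOC(=O)C(C)(C)Oc1cc(OCc2ccccc2)c(C(=O)OC)c(OCc2ccccc2)c1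
F6 | step 1 | 2-[3,5-bis(benzyloxy)-4-(methoxycarbonyl)phenoxy]-2-methylpropanoic acid | OC(=O)C(C)(C)Oc1cc(OCc2ccccc2)c(C(=O)OC)c(OCc2ccccc2)c1
F7 | step 1 | methyl 2,6-bis(benzyloxy)-4-[(1-chloro-2-methyl-1-oxopropan-2-yl)oxy]benzoate | ClC(=O)C(C)(C)Oc1cc(OCc2ccccc2)c(C(=O)OC)c(OCc2ccccc2)c1
F8 | step 5 | racemic methyl 5,7-bis(benzyloxy)-3-hydroxy-2,2-dimethylchroman-6-carboxylate | COC(=O)c1c(OCc2ccccc2)cc2OC(C)(C)C(O)Cc2c1OCc1ccccc1
F9 | step 5 | methyl (3R)-5,7-bis(benzyloxy)-3-{[(2S)-2-methoxy-2-phenylacetyl]oxy}-2,2-dimethylchroman-6-carboxylate | COC(=O)c1c(OCc2ccccc2)cc2OC(C)(C)[C@H](OC(=O)[C@@H](OC)c3ccccc3)Cc2c1OCc1ccccc1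
F10 | step 5 | methyl (3S)-5,7-bis(benzyloxy)-3-{[(2S)-2-methoxy-2-phenylacetyl]oxy}-2,2-dimethylchroman-6-carboxylate | COC(=O)c1c(OCc2ccccc2)cc2OC(C)(C)[C@@H](OC(=O)[C@@H](OC)c3ccccc3)Cc2c1OCc1ccccc1
F0 | step 8 | none | none
A1 | alternative 1 | 8-prenylnaringenin (mixture at flavanone C2) | CC(C)=CCc1c(O)cc(O)c2C(=O)CC(c3ccc(O)cc3)Oc12
A2 | alternative 1 | 8-{[(2R)-3,3-dimethyloxiran-2-yl]methyl}-5,7-dihydroxy-2-(4-hydroxyphenyl)chroman-4-one (mixture at flavanone C2) | O=C1CC(c2ccc(O)cc2)Oc2c(C[C@H]3OC3(C)C)c(O)cc(O)c21
A3 | alternative 1 | angular (3''R)-3''-hydroxy-2'',2''-dimethyldihydropyrano flavanone fused at C8 and O7 (mixture at flavanone C2) | O=C1CC(c2ccc(O)cc2)Oc2c3c(cc(O)c21)OC(C)(C)[C@H](O)C3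
A4 | alternative 2 | methyl 5,7-dimethoxy-2,2-dimethyl-2H-chromene-6-carboxylate | COC(=O)c1c(OC)cc2OC(C)(C)C=Cc2c1OC
A5 | alternative 2 | methyl (3R,4R)-3,4-epoxy-5,7-dimethoxy-2,2-dimethylchroman-6-carboxylate | COC(=O)c1c(OC)cc2OC(C)(C)[C@@H]3O[C@@H]3c2c1OC
A6 | alternative 3 | methyl 3-formyl-2,6-dimethoxy-4-[(2-methyl-1-oxopropan-2-yl)oxy]benzoate | COC(=O)c1c(OC)cc(OC(C)(C)C=O)c(C=O)c1OC
A7 | alternative 3 | methyl (3S)-3-hydroxy-5,7-dimethoxy-2,2-dimethyl-4-oxochroman-6-carboxylate | COC(=O)c1c(OC)cc2OC(C)(C)[C@H](O)C(=O)c2c1OC
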